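**Plan**

1. Retrosynthetic cuts: first the pyran O–C(quaternary) bond, with the C10=C11 enol ether returned to a C10 ketone and C11–H, which gives a γ,δ-epoxy ketone. Then the C11–C1' bond (tricyclic ketone plus a C10 epoxy iodide), then the diaryl ether C–O and C11–aryl bonds of the oxepinone, and last the aryl–prenyl bond.
2. Forward order: rings A and B are bought (a dibromoresorcinol and a fluoroacetophenone). Prenylation, Pd α-arylation and an intramolecular SNAr close the oxepinone (ring C); C-alkylation attaches the C10 chain; the dihydropyran (ring D) closes last.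
3. Enabling feature: in the epoxy ketone the C10 carbonyl oxygen lies five atoms from the tertiary oxirane carbon (O=C10–C11–C1'–C2'–C3'), and C11–H is benzylic and α to C10. Opening of the epoxide by that oxygen and loss of H-11 therefore give ring D, the tertiary ether and the C10=C11 enol ether (conjugated with rings A and B) in one event.
4. Stereochemistry: both stereocentres come from one Sharpless epoxidation of nerol. The carbinol carbon keeps its C–O bond (S); the quaternary carbon is inverted on ring closure (3R epoxide gives the S ether carbon).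

Key step: step 11

Assumption: nerol, 4,6-dibromoresorcinol and 2'-fluoro-4'-hydroxyacetophenone are taken as commercial. Ring positions follow dibenzo[b,f]oxepine numbering; side-chain carbons are primed (C1' = CH2 on C11, C2' = oxirane CH, C3' = oxirane quaternary carbon); MOM = methoxymethyl.

**Step 1**
Reactants: 1 nerol, (2Z)-3,7-dimethylocta-2,6-dien-1-ol
Product: 2 [(2S,3R)-3-methyl-3-(4-methylpent-3-en-1-yl)oxiran-2-yl]methanol
Conditions: Ti(OiPr)4 (5 mol%), L-(+)-diethyl tartrate (6 mol%), t-BuOOH (isooctane), 4 Å MS, CH2Cl2, −20 °C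
Reagents that add atoms: tert-butyl hydroperoxide, CC(C)(C)OO
Why: Sharpless asymmetric epoxidation is directed by the allylic hydroxyl to the 2,3-olefin only and, with the L-(+)-tartrate ligand, should deliver oxygen to the face that gives C2 (S) and C3 (R) of the cis-epoxide.

**Step 2**
Reactants: 2 [(2S,3R)-3-methyl-3-(4-methylpent-3-en-1-yl)oxiran-2-yl]methanol
Product: 3 (2R,3R)-2-(iodomethyl)-3-methyl-3-(4-methylpent-3-en-1-yl)oxirane
Conditions: PPh3, I2, imidazole, CH2Cl2, 0 °C
Reagents that add atoms: iodine, II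
Why: Appel-type (Garegg–Samuelsson) iodination should convert the primary alcohol into the iodide by SN2 displacement at C1 without touching the epoxide stereocentres (the C2 descriptor changes only through CIP priority).

**Step 3**
Reactants: 4 4,6-dibromobenzene-1,3-diol
Product: 5 1,5-dibromo-2,4-bis(triisopropylsilyloxy)benzene
Conditions: iPr3SiCl, imidazole, DMF, 40 °C
Reagents that add atoms: chlorotriisopropylsilane, CC(C)[Si](Cl)(C(C)C)C(C)C
Why: imidazole-promoted silylation should protect both phenols, the bulky triisopropylsilyl groups being chosen because they resist O-to-C silyl migration in the ortho-lithiated species of the next step.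

**Step 4**
Reactants: 5 1,5-dibromo-2,4-bis(triisopropylsilyloxy)benzene
Product: 7 1-bromo-5-(3-methylbut-2-en-1-yl)-2,4-bis(triisopropylsilyloxy)benzene, via aryllithium 6 (not isolated)
Conditions: n-BuLi (1.0 equiv), THF, −78 °C; then CuBr·SMe2 (0.2 equiv), prenyl bromide, −78 to 0 °C
Reagents that add atoms: prenyl bromide (1-bromo-3-methylbut-2-ene), CC(C)=CCBr
Why: bromine–lithium exchange should stop after one of the two equivalent bromides (the aryllithium resists a second exchange), and copper-assisted SN2 allylation at the primary carbon of prenyl bromide installs the prenyl group.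

**Step 5**
Reactants: 8 1-(2-fluoro-4-hydroxyphenyl)ethan-1-one
Product: 9 1-[2-fluoro-4-(methoxymethoxy)phenyl]ethan-1-one
Conditions: MeOCH2Cl, iPr2NEt, CH2Cl2, 0 °C to rt
Reagents that add atoms: chloromethyl methyl ether, COCCl
Why: O-alkylation of the acidic phenol gives a MOM acetal that is stable to base, fluoride and palladium and, unlike a free phenoxide, does not switch off the later SNAr.

**Step 6**
Reactants: 7 1-bromo-5-(3-methylbut-2-en-1-yl)-2,4-bis(triisopropylsilyloxy)benzene; 9 1-[2-fluoro-4-(methoxymethoxy)phenyl]ethan-1-one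
Product: 10 1-[2-fluoro-4-(methoxymethoxy)phenyl]-2-[5-(3-methylbut-2-en-1-yl)-2,4-bis(triisopropylsilyloxy)phenyl]ethan-1-one
Conditions: Pd2(dba)3 (2 mol%), XPhos (5 mol%), K3PO4, toluene, 80 °C
Reagents that add atoms: none
Why: Buchwald–Hartwig-type palladium-catalysed α-arylation of the methyl ketone enolate should form the C11–aryl bond, mono-arylation being favoured by the ortho-substituted bromide and the mild phosphate base sparing the silyl ethers and the aryl fluoride.

**Step 7**
Reactants: 10 1-[2-fluoro-4-(methoxymethoxy)phenyl]-2-[5-(3-methylbut-2-en-1-yl)-2,4-bis(triisopropylsilyloxy)phenyl]ethan-1-one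
Product: 12 3-hydroxy-7-(methoxymethoxy)-2-(3-methylbut-2-en-1-yl)dibenzo[b,f]oxepin-10(11H)-one, via dicaesium diphenolate 11 (not isolated)
Conditions: CsF (4 equiv), DMF, rt then 90 °C; then 1 M HCl (aq.) to pH 5
Reagents that add atoms: none
Why: fluoride cleaves both aryl silyl ethers, and the phenoxide ortho to the benzylic carbon should displace the ketone-activated ortho-fluoride (intramolecular SNAr) to close the seven-membered diaryl ether ring C, the second phenoxide having no intramolecular partner.

**Step 8**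
Reactants: 12 3-hydroxy-7-(methoxymethoxy)-2-(3-methylbut-2-en-1-yl)dibenzo[b,f]oxepin-10(11H)-one
Product: 13 3,7-dihydroxy-2-(3-methylbut-2-en-1-yl)dibenzo[b,f]oxepin-10(11H)-one
Conditions: 2 M HCl, MeOH/THF, 40 °C
Reagents that add atoms: none
Why: acid-catalysed methanolysis of the aryl MOM acetal should free the ring-B phenol under conditions that the ketone, the diaryl ether and the prenyl group tolerate.

**Step 9**
Reactants: 13 3,7-dihydroxy-2-(3-methylbut-2-en-1-yl)dibenzo[b,f]oxepin-10(11H)-one
Product: 14 2-(3-methylbut-2-en-1-yl)-3,7-bis(triisopropylsilyloxy)dibenzo[b,f]oxepin-10(11H)-one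
Conditions: iPr3SiCl, imidazole, DMAP (cat.), DMF, 40 °C
Reagents that add atoms: chlorotriisopropylsilane, CC(C)[Si](Cl)(C(C)C)C(C)C
Why: silylation of both phenols gives base-stable, fluoride-labile protection, so that the last deprotection needs no acid.

**Step 10**
Reactants: 14 2-(3-methylbut-2-en-1-yl)-3,7-bis(triisopropylsilyloxy)dibenzo[b,f]oxepin-10(11H)-one; 3 (2R,3R)-2-(iodomethyl)-3-methyl-3-(4-methylpent-3-en-1-yl)oxirane
Product: 16 11-{[(2S,3R)-3-methyl-3-(4-methylpent-3-en-1-yl)oxiran-2-yl]methyl}-2-(3-methylbut-2-en-1-yl)-3,7-bis(triisopropylsilyloxy)dibenzo[b,f]oxepin-10(11H)-one (both C11 epimers), via lithium enolate 15 (not isolated)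
Conditions: LiN(SiMe3)2 (1.05 equiv), THF, −78 °C; then 3, −78 to −10 °C; pH 7 buffer
Reagents that add atoms: none
Why: C-alkylation of the benzylic ketone lithium enolate by the soft primary iodide (SN2 at CH2–I) should join the two fragments with the epoxide stereocentres untouched; C11 forms as an epimer mixture that is irrelevant because C11 becomes sp2 in step 11.

**Step 11**
Reactants: 16 11-{[(2S,3R)-3-methyl-3-(4-methylpent-3-en-1-yl)oxiran-2-yl]methyl}-2-(3-methylbut-2-en-1-yl)-3,7-bis(triisopropylsilyloxy)dibenzo[b,f]oxepin-10(11H)-one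
Product: 17 triethylsilyl ether of the bis(triisopropylsilyl)-protected target: (2S,3S)-2-methyl-2-(4-methylpent-3-en-1-yl)-3-(triethylsilyloxy)-3,4-dihydro-2H-pyran fused across C10=C11 of the dibenzo[b,f]oxepine (pyran O on C10; pyran CH2 on C11) carrying 2-prenyl and 3,7-bis(triisopropylsilyloxy) groups
Conditions: Et3SiOTf (1.3 equiv), 2,6-di-tert-butyl-4-methylpyridine (2 equiv), 4 Å MS, CH2Cl2, −78 to −30 °C; then Et3N, NaHCO3 (aq.)
Reagents that add atoms: triethylsilyl trifluoromethanesulfonate, CC[Si](CC)(CC)OS(=O)(=O)C(F)(F)F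
Why: Proposed new method: silylation of the epoxide oxygen should give a silyloxonium ion whose tertiary carbon C3' is attacked from the backside by the C10 carbonyl oxygen, and the resulting cyclic oxocarbenium ion (stabilised by the para-silyloxyphenyl ring B) should lose the benzylic C11 proton to the hindered pyridine, so that ring D and the tetrasubstituted C10=C11 enol ether arise in one operation with the carbinol oxygen capped as its triethylsilyl ether. The closest known reaction types are the Lewis-acid- or silyl-triflate-promoted endo-selective opening of trisubstituted epoxides by carbonyl oxygens (carbonates, carbamates, and ketones giving bicyclic ketals), the acid-mediated cyclisation of ortho-(2,3-epoxyprenyl)phenols to chroman-3-ols, and the silyl triflate/amine conversion of ketals into enol ethers. The ring closes in the 6-endo-tet mode at the epoxide (O, C10, C11, C1', C2', C3'). The quaternary stereocentre is set by inversion at C3' (3R epoxide gives the S ether carbon), the carbinol stereocentre keeps the C2'–O bond made in step 1, and the C11 epimers converge because C11 becomes sp2. The step needs attack at the tertiary and not the secondary epoxide carbon (5-exo), and proton loss in preference to ketal formation, hydride shift or elimination to an allylic silyl ether. These are secured by the cation-stabilising substitution at C3', the weakly nucleophilic carbonyl oxygen (late but still invertive transition state), the acidity of the doubly activated C11–H and the proton-selective base.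

**Step 12**
Reactants: 17 triethylsilyl ether of the bis(triisopropylsilyl)-protected target
Product: 18 target CNP0185870.1, the (2S,3S)-3-hydroxy-2-methyl-2-(4-methylpent-3-en-1-yl)dihydropyrano-fused 2-prenyl-dibenzo[b,f]oxepine-3,7-diol
Conditions: Bu4NF (4 equiv), AcOH (4 equiv), THF, 0 °C to rt
Reagents that add atoms: none
Why: buffered fluoride desilylation should cleave the two aryl triisopropylsilyl ethers and the secondary triethylsilyl ether without acid, leaving the enol ether, the two trisubstituted olefins and both stereocentres untouched.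

**Compound list**

1 | nerol, (2Z)-3,7-dimethylocta-2,6-dien-1-ol | CC(C)=CCC/C(C)=C\CO | starting material
2 | [(2S,3R)-3-methyl-3-(4-methylpent-3-en-1-yl)oxiran-2-yl]methanol | CC(C)=CCC[C@@]1(C)O[C@H]1CO | intermediate
3 | (2R,3R)-2-(iodomethyl)-3-methyl-3-(4-methylpent-3-en-1-yl)oxirane | CC(C)=CCC[C@@]1(C)O[C@H]1CI | intermediate
4 | 4,6-dibromobenzene-1,3-diol | Oc1cc(O)c(Br)cc1Br | starting material
5 | 1,5-dibromo-2,4-bis(triisopropylsilyloxy)benzene | CC(C)[Si](Oc1cc(O[Si](C(C)C)(C(C)C)C(C)C)c(Br)cc1Br)(C(C)C)C(C)C | intermediate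
6 | [5-bromo-2,4-bis(triisopropylsilyloxy)phenyl]lithium | [Li]c1cc(Br)c(O[Si](C(C)C)(C(C)C)C(C)C)cc1O[Si](C(C)C)(C(C)C)C(C)C | intermediate
7 | 1-bromo-5-(3-methylbut-2-en-1-yl)-2,4-bis(triisopropylsilyloxy)benzene | CC(C)=CCc1cc(Br)c(O[Si](C(C)C)(C(C)C)C(C)C)cc1O[Si](C(C)C)(C(C)C)C(C)C | intermediate
8 | 1-(2-fluoro-4-hydroxyphenyl)ethan-1-one | CC(=O)c1ccc(O)cc1F | starting material
9 | 1-[2-fluoro-4-(methoxymethoxy)phenyl]ethan-1-one | COCOc1ccc(C(C)=O)c(F)c1 | intermediate
10 | 1-[2-fluoro-4-(methoxymethoxy)phenyl]-2-[5-(3-methylbut-2-en-1-yl)-2,4-bis(triisopropylsilyloxy)phenyl]ethan-1-one | COCOc1ccc(C(=O)Cc2cc(CC=C(C)C)c(O[Si](C(C)C)(C(C)C)C(C)C)cc2O[Si](C(C)C)(C(C)C)C(C)C)c(F)c1 | intermediate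
11 | dicaesium 4-{2-[2-fluoro-4-(methoxymethoxy)phenyl]-2-oxoethyl}-6-(3-methylbut-2-en-1-yl)benzene-1,3-diolate | [Cs+].[Cs+].COCOc1ccc(C(=O)Cc2cc(CC=C(C)C)c([O-])cc2[O-])c(F)c1 | intermediate
12 | 3-hydroxy-7-(methoxymethoxy)-2-(3-methylbut-2-en-1-yl)dibenzo[b,f]oxepin-10(11H)-one | COCOc1ccc2c(c1)Oc1cc(O)c(CC=C(C)C)cc1CC2=O | intermediate
13 | 3,7-dihydroxy-2-(3-methylbut-2-en-1-yl)dibenzo[b,f]oxepin-10(11H)-one | O=C1Cc2cc(CC=C(C)C)c(O)cc2Oc2cc(O)ccc21 | intermediate
14 | 2-(3-methylbut-2-en-1-yl)-3,7-bis(triisopropylsilyloxy)dibenzo[b,f]oxepin-10(11H)-one | O=C1Cc2cc(CC=C(C)C)c(O[Si](C(C)C)(C(C)C)C(C)C)cc2Oc2cc(O[Si](C(C)C)(C(C)C)C(C)C)ccc21 | intermediate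
15 | lithium 2-(3-methylbut-2-en-1-yl)-3,7-bis(triisopropylsilyloxy)dibenzo[b,f]oxepin-10-olate | [Li+].[O-]C1=Cc2cc(CC=C(C)C)c(O[Si](C(C)C)(C(C)C)C(C)C)cc2Oc2cc(O[Si](C(C)C)(C(C)C)C(C)C)ccc21 | intermediate
16 | 11-{[(2S,3R)-3-methyl-3-(4-methylpent-3-en-1-yl)oxiran-2-yl]methyl}-2-(3-methylbut-2-en-1-yl)-3,7-bis(triisopropylsilyloxy)dibenzo[b,f]oxepin-10(11H)-one, both C11 epimers | CC(C)=CCC[C@@]1(C)O[C@H]1CC1C(=O)c2ccc(O[Si](C(C)C)(C(C)C)C(C)C)cc2Oc2cc(O[Si](C(C)C)(C(C)C)C(C)C)c(CC=C(C)C)cc21 | intermediate
17 | triethylsilyl ether of the bis(triisopropylsilyl)-protected target (pyran C2 S, C3 S) | CC(C)=CCC[C@]1(C)OC2=C(C[C@@H]1O[Si](CC)(CC)CC)c1cc(CC=C(C)C)c(O[Si](C(C)C)(C(C)C)C(C)C)cc1Oc1cc(O[Si](C(C)C)(C(C)C)C(C)C)ccc12 | intermediate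
18 | CNP0185870.1 | CC(C)=CCC[C@]1(C)OC2=C(C[C@@H]1O)c1cc(CC=C(C)C)c(O)cc1Oc1cc(O)ccc12 | target

**Totals**

Total step count: 12.
Longest linear sequence: 9 steps (steps 3, 4, 6, 7, 8, 9, 10, 11, 12; from 4 to 18).

**Steps most likely to fail**

Step 11 (the proposed step). The oxocarbenium ion may be intercepted by the neighbouring silyl ether oxygen instead of losing H-11, or the ketone may be O-silylated before the epoxide is activated, so that enol-ether formation is incomplete and mixtures result. The fallback separates ring closure from enol-ether formation with known chemistry and sets out from 16. Catalytic camphorsulfonic acid in CH2Cl2 at 0 °C should drive the γ,δ-epoxy ketone to the 2,7-dioxabicyclo[2.2.1]heptane ketal F1; any hydroxy enol ether formed alongside converges in the next operation. Me3SiOTf and iPr2NEt in CH2Cl2 at −20 °C should then silylate the less hindered secondary ketal oxygen, break its bond to C10 and remove H-11, giving the trimethylsilyl ether F2. F2 is desilylated under the conditions of step 12, so the fallback comes back to the route at 18.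

Step 10. The ambident enolate may be alkylated on oxygen, or proton transfer to the product may be followed by intramolecular opening of the epoxide by the new enolate. The fallback uses a carbon-selective azaenolate and sets out from 14. Condensation with Me2NNH2 (AcOH cat., EtOH, 70 °C) should give the N,N-dimethylhydrazone F3. Deprotonation with LiN(iPr)2 in THF and alkylation with 3 at −78 °C should give the alkylated hydrazone F4. Hydrolysis with aqueous CuCl2 in THF buffered at pH 7 should release the ketone, and the fallback comes back at 16.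

Step 7. The liberated ortho-hydroxybenzyl ketone may add to its own carbonyl and dehydrate to a 2-arylbenzofuran, or enolisation may switch off the SNAr. The fallback reverses the order of bond formation and sets out from 4 and 9. Intermolecular SNAr of 4 (in excess) on 9 (K2CO3, DMF, 110 °C) should give the diaryl ether F5, and MeOCH2Cl/iPr2NEt its MOM ether F6. Intramolecular palladium-catalysed ketone α-arylation (Pd2(dba)3, XPhos, K3PO4, toluene, 90 °C) at the bromide ortho to the ether oxygen, the only one that can reach the enolate, should close ring C to the bromo-oxepinone F7. Stille coupling with tributyl(3-methylbut-2-en-1-yl)stannane (Pd(PPh3)4, DMF, 90 °C) should give the bis-MOM prenyl ketone F8. Both MOM groups are removed under the conditions of step 8, and the fallback comes back at 13.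

**Further compounds**

F1 | step 11 | 2,7-dioxabicyclo[2.2.1]heptane ketal of 16 (C10 as ketal carbon bonded to the C2' and C3' oxygens; C2' S, C3' S; C11 epimers) | CC(C)=CCC[C@]1(C)O[C@]23O[C@H]1CC2c1cc(CC=C(C)C)c(O[Si](C(C)C)(C(C)C)C(C)C)cc1Oc1cc(O[Si](C(C)C)(C(C)C)C(C)C)ccc13
F2 | step 11 | trimethylsilyl ether of the bis(triisopropylsilyl)-protected target | CC(C)=CCC[C@]1(C)OC2=C(C[C@@H]1O[Si](C)(C)C)c1cc(CC=C(C)C)c(O[Si](C(C)C)(C(C)C)C(C)C)cc1Oc1cc(O[Si](C(C)C)(C(C)C)C(C)C)ccc12
F3 | step 10 | N,N-dimethylhydrazone of 14 | CN(C)N=C1Cc2cc(CC=C(C)C)c(O[Si](C(C)C)(C(C)C)C(C)C)cc2Oc2cc(O[Si](C(C)C)(C(C)C)C(C)C)ccc21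
F4 | step 10 | N,N-dimethylhydrazone of 16 | CC(C)=CCC[C@@]1(C)O[C@H]1CC1C(=NN(C)C)c2ccc(O[Si](C(C)C)(C(C)C)C(C)C)cc2Oc2cc(O[Si](C(C)C)(C(C)C)C(C)C)c(CC=C(C)C)cc21
F5 | step 7 | 1-[2-(2,4-dibromo-5-hydroxyphenoxy)-4-(methoxymethoxy)phenyl]ethan-1-one | COCOc1ccc(C(C)=O)c(Oc2cc(O)c(Br)cc2Br)c1
F6 | step 7 | 1-{2-[2,4-dibromo-5-(methoxymethoxy)phenoxy]-4-(methoxymethoxy)phenyl}ethan-1-one | COCOc1ccc(C(C)=O)c(Oc2cc(OCOC)c(Br)cc2Br)c1
F7 | step 7 | 2-bromo-3,7-bis(methoxymethoxy)dibenzo[b,f]oxepin-10(11H)-one | COCOc1ccc2c(c1)Oc1cc(OCOC)c(Br)cc1CC2=O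
F8 | step 7 | 3,7-bis(methoxymethoxy)-2-(3-methylbut-2-en-1-yl)dibenzo[b,f]oxepin-10(11H)-one | COCOc1ccc2c(c1)Oc1cc(OCOC)c(CC=C(C)C)cc1CC2=O
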